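(All runs were generated by integration on assumed constants.)

The east run lost 43.2% of its starting material in 5.00 min, and the south-east run lost 72.2% in the same time. You want to know what these runs say about two new flasks.

| setting | east | south-east | larch | birch |
|---|---|---|---|---|
| starting material | 13 mM | 30 mM | 20 mM | 20 mM |
| coupling partner | 60 mM | 60 mM | 60.0 mM | 60.0 mM |
| temperature | −25 °C | −12 °C | −20 °C | −5 °C |
| remark | run made earlier | run made earlier |  |  |
| time |  |  | 2.0 h | 2.0 h |

| run | time / min | single product / % | starting material / % |
|---|---|---|---|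
| east | 5.00 | 36.1 | 56.8 |
| east | 15.0 | 52.2 | 24.3 |
| east | 25.0 | 52.0 | 8.4 |
| east | 40.0 | 49.3 | 2.2 |
| east | 60.0 | 44.0 | 0 |
| east | 80.0 | 40.8 | 0 |
| south-east | 5.00 | 42.9 | 27.8 |
| south-east | 15.0 | 42.4 | 5.0 |
| south-east | 25.0 | 37.8 | 1.2 |
| south-east | 40.0 | 27.0 | 0.1 |
| south-east | 60.0 | 21.8 | 0 |
| south-east | 80.0 | 15.7 | 0 |

(readings scatter by 1 percentage point)

- what may be going on: single product <-> isomer of the product; coupling partner + bis adduct -> triple product; coupling partner + single product -> bis adduct; coupling partner <-> dormant form; single product -> over-reaction product; starting material + coupling partner -> single product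

* the flask with the highest amount of single product, in percent of the starting material charged ("all alike" if they lie within 1.5 percentage points) (larch / birch / all alike)
* final single product, as a percentage of the starting material charged, in larch
* final single product, as a percentage of the starting material charged, in birch

My own reckoning is a ladder, fastest rung first. Each rate constant is interpolated in ln against temperature, which is a rough rule outside the runs.

Rung one is the starting material. Call k its apparent first-order constant. It is no true constant: the south-east run gives 0.172 min⁻¹ between 5.00 min and 15.0 min, so take it as a rough figure. From the first reading of each run: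

k(east) = 0.113 min⁻¹, k(south-east) = 0.256 min⁻¹

k(larch) = 0.155 min⁻¹, a life of 6.46 min

Rung two is the tail. Call λ the first-order constant at which single product falls once the starting material has nearly left:

λ(east) = 0.00473 min⁻¹, λ(south-east) = 0.0160 min⁻¹

λ(larch) = 0.00755 min⁻¹, λ(birch) = 0.0308 min⁻¹

This tail constant gives larch a life of 132 min, much longer than the starting material's. So the flask first fills, then drains.

Rung three is the start of the drain. Running both tails back to zero time gives a mean height P:

P = 58.0%

Y = P·exp(−λt): larch 23.4%, birch 1.45%

The forecast says larch, with 24% in larch and 3% in birch, above my birch figure: “Larch clearly wins.”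

Larch gives 22.5% and birch 0.141%, so larch holds more.

    single product ⇌ isomer of the product (K = 0.570, k = 0.00185 s⁻¹, Ea = 82.0 kJ mol⁻¹, ΔH = 2.00 kJ mol⁻¹)
    coupling partner + bis adduct → triple product (k = 0.0397 M⁻¹ s⁻¹, Ea = 38.0 kJ mol⁻¹)
    coupling partner + single product → bis adduct (k = 0.00516 M⁻¹ s⁻¹, Ea = 56.0 kJ mol⁻¹)
    coupling partner ⇌ dormant form (K = 0.0900, k = 5.75 × 10⁻⁴ s⁻¹, Ea = 73.0 kJ mol⁻¹, ΔH = −43.0 kJ mol⁻¹)
    single product → over-reaction product (k = 9.03 × 10⁻⁵ s⁻¹, Ea = 84.0 kJ mol⁻¹)
    starting material + coupling partner → single product (k = 0.0516 M⁻¹ s⁻¹, Ea = 47.0 kJ mol⁻¹)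
    (constants at −20 °C)

Larch fell from 36.6% at 1.00 h to 22.5% at 2.0 h, a tail of 0.00811 min⁻¹ against λ(larch) of 0.00755 min⁻¹. To put the forecast for larch out, a run must shift it: 5 points came at a reading of 2.55 h. The birch reading at 50 min held 4.48%, and from there birch fell at 0.0494 min⁻¹ against λ(birch) of 0.0308 min⁻¹.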